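**Retrosynthetic overview**

1. The 5-OH of target 27 is traced back to the 5-OMe of (2S)-5,7-dimethoxyflavanone 26. This methoxy group lies peri to the C4 carbonyl and is the only one a chelating magnesium halide should cleave.
2. Ring C of 26 is cut at O1–C8a and at C4–C4a, giving the alkoxide of the (S)-β-silyloxy Weinreb amide 13 and 3,5-dimethoxybenzyne 23 (from silyl triflate 21). The ring closes through the aryl–acyl bond when the aryl anion born in the O-arylation attacks the amide.
3. Enabling feature: in ring A the ether oxygen O1 (on C8a) and the ketone carbon C4 (on C4a) sit on neighbouring carbons, and C5 beside C4a carries oxygen. A 3-methoxyaryne takes up an O-nucleophile meta and a carbon electrophile ortho to its methoxy group, which is exactly this pattern.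
4. C2, the only stereocentre, is set beforehand by asymmetric transfer hydrogenation of β-keto amide 11. Amide 11 comes from aldehyde 7 (aryl bromide → arylcopper → geranylation) and the enolate of N-methoxy-N-methylacetamide.
5. Ring order: rings A and B are bought as benzene rings (14 and 1); ring C is the only ring formed, in step 10.

Key step: step 10

Assumption: compounds 1, 3, 8 and 14 (and 5-methoxyresorcinol, used only in a fallback) are taken as commercial; the single stereocentre of the target is (2S).

**Route**

Step 1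
Reactants: 1 2-bromo-3,4-dimethoxybenzaldehyde
Product: 2 2-(2-bromo-3,4-dimethoxyphenyl)-1,3-dioxolane
Conditions: HOCH2CH2OH, TsOH·H2O (cat.), toluene, reflux, Dean–Stark
Reagents that add atoms: ethylene glycol, OCCO
Why: Acid-catalysed acetalisation with azeotropic removal of water (dioxolane protection) masks the aldehyde so that step 2 can use an aryllithium.

Step 2
Reactants: 2 2-(2-bromo-3,4-dimethoxyphenyl)-1,3-dioxolane, 3 geranyl bromide
Product: 7 2-[(2E)-3,7-dimethylocta-2,6-dien-1-yl]-3,4-dimethoxybenzaldehyde, via aryllithium 4 (not isolated), via arylcopper 5 (not isolated), via geranylated dioxolane 6 (not isolated)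
Conditions: n-BuLi, THF, −78 °C; CuBr·SMe2, −78 → −40 °C; 3, −40 → 0 °C; then 2 M HCl, THF, rt
Reagents that add atoms: water, O
Why: Bromine–lithium exchange, transmetalation to the arylcopper and SN2 allylic substitution at the primary carbon of 3 should install the geranyl group with the (E)-alkene intact (attack at the tertiary γ-carbon would build a quaternary centre and is disfavoured), and the aqueous acid of the work-up hydrolyses the dioxolane.

Step 3
Reactants: 7 2-[(2E)-3,7-dimethylocta-2,6-dien-1-yl]-3,4-dimethoxybenzaldehyde, 8 N-methoxy-N-methylacetamide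
Product: 10 rac-3-{2-[(2E)-3,7-dimethylocta-2,6-dien-1-yl]-3,4-dimethoxyphenyl}-3-hydroxy-N-methoxy-N-methylpropanamide, via lithium enolate 9 (not isolated)
Conditions: LiN(iPr)2, 8, THF, −78 °C; then 7; aq. NH4Cl
Reagents that add atoms: none
Why: Aldol addition of the lithium amide enolate builds the three-carbon chain under purely basic conditions (no Lewis acid that could trigger Prins-type attack of the ortho geranyl alkene on the aldehyde); the carbinol centre forms as a racemate and is deliberately erased in step 4.

Step 4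
Reactants: 10 rac-3-hydroxy Weinreb amide
Product: 11 3-{2-[(2E)-3,7-dimethylocta-2,6-dien-1-yl]-3,4-dimethoxyphenyl}-N-methoxy-N-methyl-3-oxopropanamide
Conditions: Dess–Martin periodinane, NaHCO3, CH2Cl2, 0 °C → rt
Reagents that add atoms: none
Why: Dess–Martin oxidation of the benzylic secondary alcohol should give the β-keto amide without touching the trisubstituted alkenes, and it removes the racemic centre so that it can be reset under catalyst control.

Step 5
Reactants: 11 β-keto Weinreb amide
Product: 12 (3S)-3-{2-[(2E)-3,7-dimethylocta-2,6-dien-1-yl]-3,4-dimethoxyphenyl}-3-hydroxy-N-methoxy-N-methylpropanamide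
Conditions: RuCl[(S,S)-TsDPEN](p-cymene) (1 mol %), HCO2H/Et3N (5:2), CH2Cl2, 30 °C
Reagents that add atoms: none
Why: Noyori–Ikariya asymmetric transfer hydrogenation, in which the (S,S)-TsDPEN ruthenium hydride delivers H to the Re face of the aryl ketone through the six-membered hydrogen-transfer transition state with the substrate aryl group next to the η6-cymene ligand (CH/π contact), the same sense that turns acetophenone into (S)-1-phenylethanol, so the (3S) carbinol is expected while the isolated alkenes, the N–O bond and the aryl ethers stay inert.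

Step 6
Reactants: 12 (3S)-hydroxy Weinreb amide
Product: 13 (3S)-3-{2-[(2E)-3,7-dimethylocta-2,6-dien-1-yl]-3,4-dimethoxyphenyl}-N-methoxy-N-methyl-3-[(trimethylsilyl)oxy]propanamide
Conditions: N-(trimethylsilyl)imidazole, CH2Cl2, rt
Reagents that add atoms: N-(trimethylsilyl)imidazole, C[Si](C)(C)n1ccnc1
Why: O-Silylation of the secondary alcohol with a silylimidazole gives the trimethylsilyl ether that serves in step 10 as a proton-free alkoxide source, with imidazole as the only by-product and no effect on the stereocentre.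

Step 7
Reactants: 14 3,5-dimethoxyphenol
Product: 15 3,5-dimethoxyphenyl N-isopropylcarbamate
Conditions: i-PrNCO, Et3N (cat.), CH2Cl2, rt
Reagents that add atoms: isopropyl isocyanate, CC(C)N=C=O
Why: Base-catalysed addition of the phenol to the isocyanate (carbamoylation) gives an N-isopropyl carbamate, a strong directing group for ortho-metalation that can later be cleaved under mild base.

Step 8
Reactants: 15 3,5-dimethoxyphenyl N-isopropylcarbamate
Product: 19 3,5-dimethoxy-2-(trimethylsilyl)phenyl N-isopropylcarbamate, via N-silyl carbamate 16 (not isolated), via ortho-lithiated carbamate 17 (not isolated), via bis-silyl carbamate 18 (not isolated)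
Conditions: TMSOTf, TMEDA, Et2O, 0 °C → rt; n-BuLi, TMEDA, −78 °C; TMSCl, −78 °C → rt; aq. NaHSO4
Reagents that add atoms: chlorotrimethylsilane, C[Si](C)(C)Cl
Why: Directed ortho-metalation, in which after in situ N-silylation of the carbamate N–H the base removes the ring proton between the carbamate and a methoxy group (the doubly activated position, the same on both sides by symmetry), the silyl chloride quenches the aryllithium and the N–Si bond is hydrolysed on work-up.

Step 9
Reactants: 19 3,5-dimethoxy-2-(trimethylsilyl)phenyl N-isopropylcarbamate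
Product: 21 3,5-dimethoxy-2-(trimethylsilyl)phenyl trifluoromethanesulfonate, via silyl phenoxide 20 (not isolated)
Conditions: DBU, Et2NH, MeCN, 40 °C; then PhNTf2, rt
Reagents that add atoms: N-phenylbis(trifluoromethanesulfonimide), O=S(=O)(N(c1ccccc1)S(=O)(=O)C(F)(F)F)C(F)(F)F
Why: DBU-mediated E1cB cleavage of the N–H carbamate (the isocyanate is scavenged by Et2NH) frees the phenoxide, which is triflated in the same pot to give the ortho-silylaryl triflate aryne precursor.

Step 10
Reactants: 13 (3S)-silyloxy Weinreb amide, 21 3,5-dimethoxy-2-(trimethylsilyl)phenyl trifluoromethanesulfonate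
Product: 26 (2S)-2-{2-[(2E)-3,7-dimethylocta-2,6-dien-1-yl]-3,4-dimethoxyphenyl}-5,7-dimethoxy-2,3-dihydro-4H-chromen-4-one, via potassium alkoxide 22 (not isolated), via aryne 23 (not isolated), via aryl anion 24 (not isolated), via aminal alkoxide 25 (not isolated)
Conditions: KF, 18-crown-6, THF, 0 °C → rt (21 added slowly, 1.5 equiv); then AcOH, 0 °C
Reagents that add atoms: none
Why: Proposed new method: fluoride strips the O–SiMe3 group of 13 to give the proton-free alkoxide 22 and, by 1,2-elimination of Me3SiF and triflate from 21, the aryne 23; the alkoxide oxygen adds to the aryne carbon meta to the flanking methoxy group, so the aryl anion 24 sits ortho to that methoxy group (inductive stabilisation, aryne distortion model), and this anion attacks the Weinreb carbonyl to forge the aryl–acyl bond of ring C. The closest known reaction type is the aryne annulation of salicylate esters, where a phenoxide adds to the aryne and the aryl anion acylates intramolecularly to give xanthones, together with aryne insertions into C–O and C–N bonds by the same addition/acyl-trapping sequence; new here are the secondary aliphatic alkoxide unmasked from a silyl ether and the Weinreb amide as acceptor. Ring C closes by a 6-exo-trig anionic acylation (Parham-type), and the aminal alkoxide 25 should persist until the acetic acid quench because MeN(OMe)− is a poor leaving group, so the base-sensitive flavanone is only set free under weakly acidic conditions, where ring-opening to the chalcone and loss of configuration are not expected. No stereocentre is created: C2 is carried over from 12 with retention because its C–O bond is never broken, and the transient C4 aminal centre disappears on collapse to the ketone. The step needs regioselective aryne capture, secured by the methoxy group beside the triple bond, and acylation faster than protonation or α-deprotonation/β-elimination, secured by the absence of any O–H (silyl ether as alkoxide source), the aprotic medium and the six-membered transition state of the acyl transfer.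

Step 11
Reactants: 26 (2S)-5,7-dimethoxyflavanone
Product: 27 (2S)-2-{2-[(2E)-3,7-dimethylocta-2,6-dien-1-yl]-3,4-dimethoxyphenyl}-5-hydroxy-7-methoxy-2,3-dihydro-4H-chromen-4-one (CNP0332239.1)
Conditions: MgI2·OEt2 (from Mg and I2 in Et2O), THF, 50 °C; then aq. Na2S2O3, dilute HCl
Reagents that add atoms: none
Why: Chelation-controlled ether cleavage, in which magnesium binds the C4 carbonyl and the peri 5-methoxy oxygen and iodide removes that methyl group by SN2 (a known regioselective demethylation ortho to a carbonyl group), while the unchelated methoxy groups, the alkenes and the C2 stereocentre should be left untouched by this mild Lewis acid.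

**Compound list**

1 | 2-bromo-3,4-dimethoxybenzaldehyde | O=Cc1ccc(OC)c(OC)c1Br | starting material
2 | 2-(2-bromo-3,4-dimethoxyphenyl)-1,3-dioxolane | COc1ccc(C2OCCO2)c(Br)c1OC | intermediate
3 | geranyl bromide, (2E)-1-bromo-3,7-dimethylocta-2,6-diene | BrC/C=C(\C)CCC=C(C)C | starting material
4 | 2-(2-lithio-3,4-dimethoxyphenyl)-1,3-dioxolane (aryllithium, not isolated) | [Li]c1c(C2OCCO2)ccc(OC)c1OC | intermediate
5 | [6-(1,3-dioxolan-2-yl)-2,3-dimethoxyphenyl]copper (arylcopper, not isolated) | [Cu]c1c(C2OCCO2)ccc(OC)c1OC | intermediate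
6 | 2-{2-[(2E)-3,7-dimethylocta-2,6-dien-1-yl]-3,4-dimethoxyphenyl}-1,3-dioxolane (not isolated) | COc1ccc(C2OCCO2)c(C/C=C(\C)CCC=C(C)C)c1OC | intermediate
7 | 2-[(2E)-3,7-dimethylocta-2,6-dien-1-yl]-3,4-dimethoxybenzaldehyde | COc1ccc(C=O)c(C/C=C(\C)CCC=C(C)C)c1OC | intermediate
8 | N-methoxy-N-methylacetamide | CC(=O)N(C)OC | starting material
9 | lithium enolate of N-methoxy-N-methylacetamide (not isolated) | [Li]OC(=C)N(C)OC | intermediate
10 | rac-3-{2-[(2E)-3,7-dimethylocta-2,6-dien-1-yl]-3,4-dimethoxyphenyl}-3-hydroxy-N-methoxy-N-methylpropanamide | COc1ccc(C(O)CC(=O)N(C)OC)c(C/C=C(\C)CCC=C(C)C)c1OC | intermediate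
11 | 3-{2-[(2E)-3,7-dimethylocta-2,6-dien-1-yl]-3,4-dimethoxyphenyl}-N-methoxy-N-methyl-3-oxopropanamide | COc1ccc(C(=O)CC(=O)N(C)OC)c(C/C=C(\C)CCC=C(C)C)c1OC | intermediate
12 | (3S)-3-{2-[(2E)-3,7-dimethylocta-2,6-dien-1-yl]-3,4-dimethoxyphenyl}-3-hydroxy-N-methoxy-N-methylpropanamide | O[C@H](c1ccc(OC)c(OC)c1C/C=C(\C)CCC=C(C)C)CC(=O)N(C)OC | intermediate
13 | (3S)-3-{2-[(2E)-3,7-dimethylocta-2,6-dien-1-yl]-3,4-dimethoxyphenyl}-N-methoxy-N-methyl-3-[(trimethylsilyl)oxy]propanamide | C[Si](C)(C)O[C@H](c1ccc(OC)c(OC)c1C/C=C(\C)CCC=C(C)C)CC(=O)N(C)OC | intermediate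
14 | 3,5-dimethoxyphenol | COc1cc(O)cc(OC)c1 | starting material
15 | 3,5-dimethoxyphenyl N-isopropylcarbamate | COc1cc(OC)cc(OC(=O)NC(C)C)c1 | intermediate
16 | 3,5-dimethoxyphenyl N-isopropyl-N-(trimethylsilyl)carbamate (not isolated) | COc1cc(OC)cc(OC(=O)N(C(C)C)[Si](C)(C)C)c1 | intermediate
17 | 2-lithio-3,5-dimethoxyphenyl N-isopropyl-N-(trimethylsilyl)carbamate (not isolated) | [Li]c1c(OC)cc(OC)cc1OC(=O)N(C(C)C)[Si](C)(C)C | intermediate
18 | 3,5-dimethoxy-2-(trimethylsilyl)phenyl N-isopropyl-N-(trimethylsilyl)carbamate (not isolated) | COc1cc(OC)c([Si](C)(C)C)c(OC(=O)N(C(C)C)[Si](C)(C)C)c1 | intermediate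
19 | 3,5-dimethoxy-2-(trimethylsilyl)phenyl N-isopropylcarbamate | COc1cc(OC)c([Si](C)(C)C)c(OC(=O)NC(C)C)c1 | intermediate
20 | 3,5-dimethoxy-2-(trimethylsilyl)phenol, present as its DBU-H+ phenoxide (not isolated) | COc1cc(O)c([Si](C)(C)C)c(OC)c1 | intermediate
21 | 3,5-dimethoxy-2-(trimethylsilyl)phenyl trifluoromethanesulfonate | COc1cc(OC)c([Si](C)(C)C)c(OS(=O)(=O)C(F)(F)F)c1 | intermediate
22 | potassium (1S)-alkoxide of 12 (not isolated) | [K+].[O-][C@H](c1ccc(OC)c(OC)c1C/C=C(\C)CCC=C(C)C)CC(=O)N(C)OC | intermediate
23 | 3,5-dimethoxybenzyne (1,2-didehydro-3,5-dimethoxybenzene, not isolated) | COC1=CC(OC)=CC#C1 | intermediate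
24 | potassium 2-{[(1S)-1-aryl-3-[methoxy(methyl)amino]-3-oxopropyl]oxy}-4,6-dimethoxyphenyl anion, aryl = 2-geranyl-3,4-dimethoxyphenyl (not isolated) | [K+].COc1cc(OC)[c-]c(O[C@H](c2ccc(OC)c(OC)c2C/C=C(\C)CCC=C(C)C)CC(=O)N(C)OC)c1 | intermediate
25 | potassium (2S)-2-aryl-5,7-dimethoxy-4-[methoxy(methyl)amino]chroman-4-olate, aryl as in 24, C4 unassigned (not isolated) | [K+].COc1cc(OC)c2c(c1)O[C@H](c1ccc(OC)c(OC)c1C/C=C(\C)CCC=C(C)C)CC2([O-])N(C)OC | intermediate
26 | (2S)-2-{2-[(2E)-3,7-dimethylocta-2,6-dien-1-yl]-3,4-dimethoxyphenyl}-5,7-dimethoxy-2,3-dihydro-4H-chromen-4-one | COc1cc(OC)c2c(c1)O[C@H](c1ccc(OC)c(OC)c1C/C=C(\C)CCC=C(C)C)CC2=O | intermediate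
27 | (2S)-2-{2-[(2E)-3,7-dimethylocta-2,6-dien-1-yl]-3,4-dimethoxyphenyl}-5-hydroxy-7-methoxy-2,3-dihydro-4H-chromen-4-one | COc1cc(O)c2c(c1)O[C@H](c1ccc(OC)c(OC)c1C/C=C(\C)CCC=C(C)C)CC2=O | target

**Step count and risks**

Total step count: 11. Longest linear sequence: 8 steps (steps 1–6, 10, 11); the aryne precursor branch (steps 7–9) joins at step 10.

Steps most likely to fail:

1. Step 10 (proposed new method). The aryl anion may be protonated, or may abstract a proton from the α-methylene with β-elimination of the aryloxide, faster than it acylates. Retro-aldol cleavage of the naked alkoxide, an ene reaction of the aryne with the geranyl alkenes, or capture of the aryne by fluoride may also erode the step. The fallback uses known chemistry and closes ring C through the same aryl–acyl bond, but from an aryl Grignard reagent made by halogen–metal exchange; it sets out from 11 and 19 and comes back at 26. β-Keto amide 11 is reduced with the enantiomeric catalyst RuCl[(R,R)-TsDPEN](p-cymene) in HCO2H/Et3N to the (3R)-hydroxy Weinreb amide F1. Silyl carbamate 19 undergoes ipso-iododesilylation with ICl (CH2Cl2, 0 °C) to 2-iodo-3,5-dimethoxyphenyl N-isopropylcarbamate F2, which is cleaved with DBU/Et2NH to 2-iodo-3,5-dimethoxyphenol F3. Mitsunobu etherification of F1 with F3 (PPh3, DIAD, toluene, 0 °C) proceeds with inversion to the (3S)-aryl ether Weinreb amide F4. Iodine–magnesium exchange on F4 with i-PrMgCl·LiCl (THF, −40 °C) and intramolecular acylation of the Weinreb amide (Parham cyclisation), followed by an acidic quench, should return 26.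

2. Step 11. The chelation-directed demethylation may be accompanied by loss of other methyl ethers, by attack of iodide or the Lewis acid on the geranyl alkenes, or by reversible opening of the pyranone ring that erodes the C2 configuration. The fallback carries the 5-oxygen as a MOM ether that is removed by mild acid; it sets out from 13 (with commercial 5-methoxyresorcinol) and comes back at 27. 5-Methoxyresorcinol and isopropyl isocyanate give 5-methoxy-1,3-phenylene bis(N-isopropylcarbamate) F5. In situ N-silylation, lithiation between the two carbamates and TMSCl give the 2-silyl bis-carbamate F6. Cleavage of both carbamates (DBU, Et2NH) and monotriflation with one equivalent of PhNTf2 give 3-hydroxy-5-methoxy-2-(trimethylsilyl)phenyl trifluoromethanesulfonate F7. MOMCl/i-Pr2NEt converts it into the MOM-protected aryne precursor F8. The annulation of step 10 with 13 (KF, 18-crown-6, THF; AcOH) should then give the (2S)-7-methoxy-5-(methoxymethoxy)flavanone F9. Its MOM group peri to the carbonyl is removed with dilute HCl in MeOH at rt to give 27.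

3. Step 5. The ortho geranyl group twists the aryl ketone out of the carbonyl plane, which may slow the transfer hydrogenation and lower its facial selectivity; the electron-rich benzylic alcohol may also partly ionise in formic acid. The fallback replaces catalytic ketone reduction by an auxiliary-controlled aldol C–C bond formation; it sets out from 7 and comes back at 12. An Evans syn aldol of 7 with (4S)-4-benzyl-3-(chloroacetyl)-1,3-oxazolidin-2-one (Bu2BOTf, i-Pr2NEt, CH2Cl2, −78 °C) gives the (2S,3R)-2-chloro-3-hydroxy imide F10. Zinc dust with NH4Cl in MeOH removes the chlorine to give the (3S)-3-hydroxy imide F11. Transamidation with MeNHOMe·HCl/AlMe3 (CH2Cl2, 0 °C) returns 12 and releases the auxiliary.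

**Further compounds**

F1 | step 10 | (3R)-3-{2-[(2E)-3,7-dimethylocta-2,6-dien-1-yl]-3,4-dimethoxyphenyl}-3-hydroxy-N-methoxy-N-methylpropanamide | O[C@@H](c1ccc(OC)c(OC)c1C/C=C(\C)CCC=C(C)C)CC(=O)N(C)OC
F2 | step 10 | 2-iodo-3,5-dimethoxyphenyl N-isopropylcarbamate | COc1cc(OC)c(I)c(OC(=O)NC(C)C)c1
F3 | step 10 | 2-iodo-3,5-dimethoxyphenol | COc1cc(O)c(I)c(OC)c1
F4 | step 10 | (3S)-3-{2-[(2E)-3,7-dimethylocta-2,6-dien-1-yl]-3,4-dimethoxyphenyl}-3-(2-iodo-3,5-dimethoxyphenoxy)-N-methoxy-N-methylpropanamide | COc1cc(OC)c(I)c(O[C@H](c2ccc(OC)c(OC)c2C/C=C(\C)CCC=C(C)C)CC(=O)N(C)OC)c1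
F5 | step 11 | 5-methoxy-1,3-phenylene bis(N-isopropylcarbamate) | COc1cc(OC(=O)NC(C)C)cc(OC(=O)NC(C)C)c1
F6 | step 11 | 5-methoxy-2-(trimethylsilyl)-1,3-phenylene bis(N-isopropylcarbamate) | COc1cc(OC(=O)NC(C)C)c([Si](C)(C)C)c(OC(=O)NC(C)C)c1
F7 | step 11 | 3-hydroxy-5-methoxy-2-(trimethylsilyl)phenyl trifluoromethanesulfonate | COc1cc(O)c([Si](C)(C)C)c(OS(=O)(=O)C(F)(F)F)c1
F8 | step 11 | 5-methoxy-3-(methoxymethoxy)-2-(trimethylsilyl)phenyl trifluoromethanesulfonate | COCOc1cc(OC)cc(OS(=O)(=O)C(F)(F)F)c1[Si](C)(C)C
F9 | step 11 | (2S)-2-{2-[(2E)-3,7-dimethylocta-2,6-dien-1-yl]-3,4-dimethoxyphenyl}-7-methoxy-5-(methoxymethoxy)-2,3-dihydro-4H-chromen-4-one | COc1cc(OCOC)c2c(c1)O[C@H](c1ccc(OC)c(OC)c1C/C=C(\C)CCC=C(C)C)CC2=O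
F10 | step 5 | (4S)-4-benzyl-3-[(2S,3R)-2-chloro-3-{2-[(2E)-3,7-dimethylocta-2,6-dien-1-yl]-3,4-dimethoxyphenyl}-3-hydroxypropanoyl]-1,3-oxazolidin-2-one | O[C@H](c1ccc(OC)c(OC)c1C/C=C(\C)CCC=C(C)C)[C@H](Cl)C(=O)N1[C@@H](Cc2ccccc2)COC1=O
F11 | step 5 | (4S)-4-benzyl-3-[(3S)-3-{2-[(2E)-3,7-dimethylocta-2,6-dien-1-yl]-3,4-dimethoxyphenyl}-3-hydroxypropanoyl]-1,3-oxazolidin-2-one | O[C@H](c1ccc(OC)c(OC)c1C/C=C(\C)CCC=C(C)C)CC(=O)N1[C@@H](Cc2ccccc2)COC1=O
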